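**Retrosynthetic overview**
1. The lactol (the only stereocentre) is closed last, from the 2-formylbenzoic acid set free in one acidolysis that also removes two MOM ethers and two tert-butyl esters.
2. The fumarate ester comes from the benzylic alcohol of the depsidone and mono-tert-butyl fumarate (fragment C).
3. The seven-membered depsidone ring closes by intramolecular oxa-Michael addition–elimination: a B-ring phenoxide adds to the C–F carbon of ring A, which is β to both the formyl and the ester carbonyl.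
4. The depside precursor is the ester of an A-ring acid (fragment A, from 1-bromo-3-fluoro-5-methylbenzene) with a B-ring catechol (fragment B, from benzene-1,2,4-triol), both built by directed metalations.
5. Ring order: both benzene rings are bought; temporary benzodioxole ketal, then the seven-membered dioxepinone, then the five-membered lactol.

Assumption: the stereocentre is a hemiacetal carbon that epimerises through the open formyl acid, so no reaction can fix it permanently; it is formed in the last step and the (R)-form is taken by chiral-phase chromatography, the (S)-form being recycled by re-equilibration.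

**Fragment A**

Step 1
Reactants: 1 1-bromo-3-fluoro-5-methylbenzene
Product: 2 3-fluoro-5-methylphenol
Conditions: Pd2(dba)3 (1 mol%), tBuXPhos (4 mol%), KOH, dioxane/H2O, 100 °C; then 1 M HCl
Reagents that add atoms: potassium hydroxide, [K+].[OH-]
Why: Buchwald-type Pd-catalysed hydroxylation replaces only the C–Br bond, the unactivated C–F bond being inert.

Step 2
Reactants: 2 3-fluoro-5-methylphenol
Product: 3 4-bromo-3-fluoro-5-methylphenol
Conditions: NBS (1.0 equiv), MeCN, −10 → 0 °C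
Reagents that add atoms: N-bromosuccinimide, O=C1CCC(=O)N1Br
Why: Electrophilic aromatic bromination goes para to the hydroxyl group, as it does for other 3,5-disubstituted phenols.

Step 3
Reactants: 3 4-bromo-3-fluoro-5-methylphenol
Product: 4 2-bromo-1-fluoro-5-(methoxymethoxy)-3-methylbenzene
Conditions: MOMCl, iPr2NEt, CH2Cl2, 0 °C → rt
Reagents that add atoms: chloromethyl methyl ether, COCCl
Why: O-alkylation of the phenol (MOM protection) masks the OH and adds a directing group for the next step.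

Step 4
Reactants: 4 2-bromo-1-fluoro-5-(methoxymethoxy)-3-methylbenzene
Product: 6 3-bromo-2-fluoro-6-(methoxymethoxy)-4-methylbenzaldehyde, via aryllithium 5 (not isolated)
Conditions: LDA, THF, −78 °C, 1 h; DMF, −78 → 0 °C; H2O
Reagents that add atoms: N,N-dimethylformamide, CN(C)C=O
Why: Directed ortho-metalation with an amide base removes the most acidic proton, between F and OMOM, without C–Br exchange, and DMF formylates the aryllithium.

Step 5
Reactants: 6 3-bromo-2-fluoro-6-(methoxymethoxy)-4-methylbenzaldehyde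
Product: 9 2-fluoro-3-formyl-4-(methoxymethoxy)-6-methylbenzoic acid, via amino alkoxide 7 (not isolated), via aryllithium 8 (not isolated)
Conditions: LiN(Me)CH2CH2NMe2 (from the amine and n-BuLi), THF, −78 °C; n-BuLi, −78 °C, 15 min; CO2; cold 1 M HCl to pH 3
Reagents that add atoms: carbon dioxide, O=C=O
Why: Comins in situ protection of the aldehyde as an α-amino alkoxide allows Br–Li exchange and carboxylation at −78 °C (cold enough to avoid aryne formation), and work-up returns the aldehyde.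

**Fragment B**

Step 6
Reactants: 10 benzene-1,2,4-triol
Product: 11 2,2-diphenyl-1,3-benzodioxol-5-ol
Conditions: Ph2CCl2 (1.1 equiv), neat, 170 °C, N2 stream
Reagents that add atoms: dichlorodiphenylmethane, ClC(Cl)(c1ccccc1)c1ccccc1
Why: Ketalisation with the gem-dichloride can close a ring only across the adjacent 1,2-hydroxyls, leaving the 4-OH free.

Step 7
Reactants: 11 2,2-diphenyl-1,3-benzodioxol-5-ol
Product: 12 5-(methoxymethoxy)-2,2-diphenyl-1,3-benzodioxole
Conditions: MOMCl, iPr2NEt, CH2Cl2, 0 °C → rt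
Reagents that add atoms: chloromethyl methyl ether, COCCl
Why: O-alkylation installs the MOM ether that serves as directing group in steps 8 and 10.

Step 8
Reactants: 12 5-(methoxymethoxy)-2,2-diphenyl-1,3-benzodioxole
Product: 14 [5-(methoxymethoxy)-2,2-diphenyl-1,3-benzodioxol-4-yl]methanol, via aryllithium 13 (not isolated)
Conditions: n-BuLi, THF, −78 → 0 °C; (CH2O)n, 0 °C → rt; H2O
Reagents that add atoms: formaldehyde (from paraformaldehyde), C=O
Why: Directed ortho-metalation occurs at the position flanked by OMOM and the dioxole oxygen (cooperative directing groups), and the aryllithium adds to formaldehyde.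

Step 9
Reactants: 14 [5-(methoxymethoxy)-2,2-diphenyl-1,3-benzodioxol-4-yl]methanol
Product: 15 tert-butyl{[5-(methoxymethoxy)-2,2-diphenyl-1,3-benzodioxol-4-yl]methoxy}diphenylsilane
Conditions: TBDPSCl, imidazole, DMF, rt
Reagents that add atoms: tert-butyl(chloro)diphenylsilane, CC(C)(C)[Si](Cl)(c1ccccc1)c1ccccc1
Why: Silylation of the primary alcohol gives an ether that survives organometallics, hydrogenolysis and carbonate base and is later removed by fluoride.

Step 10
Reactants: 15 tert-butyl{[5-(methoxymethoxy)-2,2-diphenyl-1,3-benzodioxol-4-yl]methoxy}diphenylsilane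
Product: 17 tert-butyl 7-{[(tert-butyldiphenylsilyl)oxy]methyl}-6-(methoxymethoxy)-2,2-diphenyl-1,3-benzodioxole-5-carboxylate, via aryllithium 16 (not isolated)
Conditions: n-BuLi, TMEDA, Et2O, 0 °C; Boc2O, −78 °C → rt; H2O
Reagents that add atoms: di-tert-butyl dicarbonate, CC(C)(C)OC(=O)OC(=O)OC(C)(C)C
Why: Directed ortho-metalation by the chelating OMOM group (its other ortho position is blocked) lithiates the adjacent C–H, and Boc2O traps the aryllithium directly as the tert-butyl ester.

Step 11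
Reactants: 17 tert-butyl 7-{[(tert-butyldiphenylsilyl)oxy]methyl}-6-(methoxymethoxy)-2,2-diphenyl-1,3-benzodioxole-5-carboxylate
Product: 19 tert-butyl 7-{[(tert-butyldiphenylsilyl)oxy]methyl}-4-formyl-6-(methoxymethoxy)-2,2-diphenyl-1,3-benzodioxole-5-carboxylate, via arylmagnesium chloride 18 (not isolated)
Conditions: TMPMgCl·LiCl, THF, 25 °C; DMF, 0 °C; H2O
Reagents that add atoms: N,N-dimethylformamide, CN(C)C=O
Why: Ester-directed magnesiation with the Knochel–Hauser base takes the last ring C–H, flanked by the ester and the dioxole oxygen, and the ester-tolerant arylmagnesium is formylated by DMF.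

Step 12
Reactants: 19 tert-butyl 7-{[(tert-butyldiphenylsilyl)oxy]methyl}-4-formyl-6-(methoxymethoxy)-2,2-diphenyl-1,3-benzodioxole-5-carboxylate
Product: 20 tert-butyl 3-{[(tert-butyldiphenylsilyl)oxy]methyl}-6-formyl-4,5-dihydroxy-2-(methoxymethoxy)benzoate
Conditions: H2 (1 atm), 10% Pd/C, EtOAc, rt, short reaction time
Reagents that add atoms: none
Why: Hydrogenolysis cleaves the doubly benzylic C–O bonds of the diphenylmethylene ketal under neutral conditions that leave the MOM ether, tert-butyl ester, silyl ether and the hindered aryl aldehyde untouched.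

**Fragment C**

Step 13
Reactants: 21 (2E)-4-ethoxy-4-oxobut-2-enoic acid (monoethyl fumarate)
Product: 22 tert-butyl ethyl (2E)-but-2-enedioate
Conditions: isobutene, H2SO4 (cat.), CH2Cl2, sealed tube, rt
Reagents that add atoms: 2-methylpropene, CC(C)=C
Why: Acid-catalysed addition of the carboxylic acid to isobutene gives the tert-butyl ester without touching the E-alkene.

Step 14
Reactants: 22 tert-butyl ethyl (2E)-but-2-enedioate
Product: 23 (2E)-4-tert-butoxy-4-oxobut-2-enoic acid (mono-tert-butyl fumarate)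
Conditions: LiOH (1.0 equiv), THF/H2O, 0 °C; then 1 M HCl
Reagents that add atoms: lithium hydroxide, [Li+].[OH-]
Why: Saponification (BAc2) is selective for the unhindered ethyl ester, the tert-butyl ester resisting hydroxide.

**Fragment union and end game**

Step 15
Reactants: 9 2-fluoro-3-formyl-4-(methoxymethoxy)-6-methylbenzoic acid; 20 tert-butyl 3-{[(tert-butyldiphenylsilyl)oxy]methyl}-6-formyl-4,5-dihydroxy-2-(methoxymethoxy)benzoate
Product: 24 tert-butyl 3-{[(tert-butyldiphenylsilyl)oxy]methyl}-4-{[2-fluoro-3-formyl-4-(methoxymethoxy)-6-methylbenzoyl]oxy}-6-formyl-5-hydroxy-2-(methoxymethoxy)benzoate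
Conditions: EDC·HCl, DMAP (10 mol%), CH2Cl2, 0 °C → rt
Reagents that add atoms: none
Why: Steglich esterification acylates the free 4-OH because the 5-OH is locked in a hydrogen bond to the ortho formyl group, and any 5-O-acyl isomer should relax to the same chelated depside by 1,2-acyl shift.

Step 16
Reactants: 24 tert-butyl 3-{[(tert-butyldiphenylsilyl)oxy]methyl}-4-{[2-fluoro-3-formyl-4-(methoxymethoxy)-6-methylbenzoyl]oxy}-6-formyl-5-hydroxy-2-(methoxymethoxy)benzoate
Product: 26 tert-butyl 9-{[(tert-butyldiphenylsilyl)oxy]methyl}-4,6-diformyl-3,8-bis(methoxymethoxy)-1-methyl-11-oxo-11H-dibenzo[b,e][1,4]dioxepine-7-carboxylate, via Meisenheimer adduct 25 (not isolated)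
Conditions: Cs2CO3, dry DMF (5 mM), 25 → 45 °C
Reagents that add atoms: none
Why: Intramolecular oxa-Michael addition–elimination (SNAr): the formyl-stabilised 5-phenoxide adds to the C–F carbon, which is β to both the formyl and the ester carbonyl of ring A, and the resulting enolate expels fluoride to close the seven-membered ring.

Step 17
Reactants: 26 tert-butyl 9-{[(tert-butyldiphenylsilyl)oxy]methyl}-4,6-diformyl-3,8-bis(methoxymethoxy)-1-methyl-11-oxo-11H-dibenzo[b,e][1,4]dioxepine-7-carboxylate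
Product: 27 tert-butyl 4,6-diformyl-9-(hydroxymethyl)-3,8-bis(methoxymethoxy)-1-methyl-11-oxo-11H-dibenzo[b,e][1,4]dioxepine-7-carboxylate
Conditions: HF·pyridine, pyridine/THF, 0 °C → rt
Reagents that add atoms: none
Why: Fluoride-mediated desilylation under buffered, non-basic conditions frees the benzylic alcohol without generating an alkoxide that could attack the neighbouring depsidone ester.

Step 18
Reactants: 27 tert-butyl 4,6-diformyl-9-(hydroxymethyl)-3,8-bis(methoxymethoxy)-1-methyl-11-oxo-11H-dibenzo[b,e][1,4]dioxepine-7-carboxylate; 23 (2E)-4-tert-butoxy-4-oxobut-2-enoic acid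
Product: 28 tert-butyl 9-({[(2E)-4-tert-butoxy-4-oxobut-2-enoyl]oxy}methyl)-4,6-diformyl-3,8-bis(methoxymethoxy)-1-methyl-11-oxo-11H-dibenzo[b,e][1,4]dioxepine-7-carboxylate
Conditions: EDC·HCl, DMAP (10 mol%), CH2Cl2, 0 °C
Reagents that add atoms: none
Why: Steglich esterification of the only free hydroxyl (a primary benzylic alcohol) with the fumarate half-ester keeps the E geometry.

Step 19
Reactants: 28 tert-butyl 9-({[(2E)-4-tert-butoxy-4-oxobut-2-enoyl]oxy}methyl)-4,6-diformyl-3,8-bis(methoxymethoxy)-1-methyl-11-oxo-11H-dibenzo[b,e][1,4]dioxepine-7-carboxylate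
Product: 30 (2E)-4-{[(1R)-11-formyl-1,4,10-trihydroxy-8-methyl-3,7-dioxo-1,3-dihydro-7H-2,6,12-trioxabenzo[5,6]cyclohepta[1,2-e]inden-5-yl]methoxy}-4-oxobut-2-enoic acid, via formyl acid 29 (not isolated)
Conditions: TFA/CH2Cl2/H2O (10:10:1), 0 °C → rt; evaporate cold; chiral-phase SFC
Reagents that add atoms: none
Why: Acidolysis removes both MOM acetals and both tert-butyl esters, and the freed 2-formylbenzoic acid closes to the hydroxyphthalide by hemiacetal formation without stereocontrol, so the (R)-lactol is taken by chiral chromatography while the (S)-form re-equilibrates through 29 and is recycled.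

**Compound list**
1 | 1-bromo-3-fluoro-5-methylbenzene | Cc1cc(F)cc(Br)c1 | starting material
2 | 3-fluoro-5-methylphenol | Cc1cc(O)cc(F)c1 | intermediate
3 | 4-bromo-3-fluoro-5-methylphenol | Cc1cc(O)cc(F)c1Br | intermediate
4 | 2-bromo-1-fluoro-5-(methoxymethoxy)-3-methylbenzene | Cc1cc(OCOC)cc(F)c1Br | intermediate
5 | [3-bromo-2-fluoro-6-(methoxymethoxy)-4-methylphenyl]lithium (not isolated) | Cc1cc(OCOC)c([Li])c(F)c1Br | intermediate
6 | 3-bromo-2-fluoro-6-(methoxymethoxy)-4-methylbenzaldehyde | Cc1cc(OCOC)c(C=O)c(F)c1Br | intermediate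
7 | lithium [3-bromo-2-fluoro-6-(methoxymethoxy)-4-methylphenyl]{[2-(dimethylamino)ethyl](methyl)amino}methanolate (not isolated) | Cc1cc(OCOC)c(C(O[Li])N(C)CCN(C)C)c(F)c1Br | intermediate
8 | lithium {[2-(dimethylamino)ethyl](methyl)amino}[2-fluoro-3-lithio-6-(methoxymethoxy)-4-methylphenyl]methanolate (not isolated) | Cc1cc(OCOC)c(C(O[Li])N(C)CCN(C)C)c(F)c1[Li] | intermediate
9 | 2-fluoro-3-formyl-4-(methoxymethoxy)-6-methylbenzoic acid | Cc1cc(OCOC)c(C=O)c(F)c1C(=O)O | intermediate
10 | benzene-1,2,4-triol | Oc1ccc(O)c(O)c1 | starting material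
11 | 2,2-diphenyl-1,3-benzodioxol-5-ol | Oc1ccc2OC(c3ccccc3)(c3ccccc3)Oc2c1 | intermediate
12 | 5-(methoxymethoxy)-2,2-diphenyl-1,3-benzodioxole | COCOc1ccc2OC(c3ccccc3)(c3ccccc3)Oc2c1 | intermediate
13 | [5-(methoxymethoxy)-2,2-diphenyl-1,3-benzodioxol-4-yl]lithium (not isolated) | COCOc1ccc2OC(c3ccccc3)(c3ccccc3)Oc2c1[Li] | intermediate
14 | [5-(methoxymethoxy)-2,2-diphenyl-1,3-benzodioxol-4-yl]methanol | COCOc1ccc2OC(c3ccccc3)(c3ccccc3)Oc2c1CO | intermediate
15 | tert-butyl{[5-(methoxymethoxy)-2,2-diphenyl-1,3-benzodioxol-4-yl]methoxy}diphenylsilane | COCOc1ccc2OC(c3ccccc3)(c3ccccc3)Oc2c1CO[Si](c4ccccc4)(c4ccccc4)C(C)(C)C | intermediate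
16 | [7-{[(tert-butyldiphenylsilyl)oxy]methyl}-6-(methoxymethoxy)-2,2-diphenyl-1,3-benzodioxol-5-yl]lithium (not isolated) | COCOc1c([Li])cc2OC(c3ccccc3)(c3ccccc3)Oc2c1CO[Si](c4ccccc4)(c4ccccc4)C(C)(C)C | intermediate
17 | tert-butyl 7-{[(tert-butyldiphenylsilyl)oxy]methyl}-6-(methoxymethoxy)-2,2-diphenyl-1,3-benzodioxole-5-carboxylate | COCOc1c(C(=O)OC(C)(C)C)cc2OC(c3ccccc3)(c3ccccc3)Oc2c1CO[Si](c4ccccc4)(c4ccccc4)C(C)(C)C | intermediate
18 | [5-(tert-butoxycarbonyl)-7-{[(tert-butyldiphenylsilyl)oxy]methyl}-6-(methoxymethoxy)-2,2-diphenyl-1,3-benzodioxol-4-yl]magnesium chloride (not isolated) | COCOc1c(C(=O)OC(C)(C)C)c([Mg]Cl)c2OC(c3ccccc3)(c3ccccc3)Oc2c1CO[Si](c4ccccc4)(c4ccccc4)C(C)(C)C | intermediate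
19 | tert-butyl 7-{[(tert-butyldiphenylsilyl)oxy]methyl}-4-formyl-6-(methoxymethoxy)-2,2-diphenyl-1,3-benzodioxole-5-carboxylate | COCOc1c(C(=O)OC(C)(C)C)c(C=O)c2OC(c3ccccc3)(c3ccccc3)Oc2c1CO[Si](c4ccccc4)(c4ccccc4)C(C)(C)C | intermediate
20 | tert-butyl 3-{[(tert-butyldiphenylsilyl)oxy]methyl}-6-formyl-4,5-dihydroxy-2-(methoxymethoxy)benzoate | COCOc1c(C(=O)OC(C)(C)C)c(C=O)c(O)c(O)c1CO[Si](c2ccccc2)(c2ccccc2)C(C)(C)C | intermediate
21 | (2E)-4-ethoxy-4-oxobut-2-enoic acid (monoethyl fumarate) | CCOC(=O)/C=C/C(=O)O | starting material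
22 | tert-butyl ethyl (2E)-but-2-enedioate | CCOC(=O)/C=C/C(=O)OC(C)(C)C | intermediate
23 | (2E)-4-tert-butoxy-4-oxobut-2-enoic acid (mono-tert-butyl fumarate) | CC(C)(C)OC(=O)/C=C/C(=O)O | intermediate
24 | tert-butyl 3-{[(tert-butyldiphenylsilyl)oxy]methyl}-4-{[2-fluoro-3-formyl-4-(methoxymethoxy)-6-methylbenzoyl]oxy}-6-formyl-5-hydroxy-2-(methoxymethoxy)benzoate (depside) | Cc1cc(OCOC)c(C=O)c(F)c1C(=O)Oc2c(O)c(C=O)c(C(=O)OC(C)(C)C)c(OCOC)c2CO[Si](c3ccccc3)(c3ccccc3)C(C)(C)C | intermediate
25 | Meisenheimer adduct, cesium enolate: ring-closed σ-adduct from addition of the 5-phenoxide of 24 to the C–F carbon (not isolated) | [Cs+].CC1=C2C(=O)Oc3c(CO[Si](c4ccccc4)(c4ccccc4)C(C)(C)C)c(OCOC)c(C(=O)OC(C)(C)C)c(C=O)c3OC2(F)C(=C[O-])C(OCOC)=C1 | intermediate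
26 | tert-butyl 9-{[(tert-butyldiphenylsilyl)oxy]methyl}-4,6-diformyl-3,8-bis(methoxymethoxy)-1-methyl-11-oxo-11H-dibenzo[b,e][1,4]dioxepine-7-carboxylate | Cc1cc(OCOC)c(C=O)c2Oc3c(C=O)c(C(=O)OC(C)(C)C)c(OCOC)c(CO[Si](c4ccccc4)(c4ccccc4)C(C)(C)C)c3OC(=O)c12 | intermediate
27 | tert-butyl 4,6-diformyl-9-(hydroxymethyl)-3,8-bis(methoxymethoxy)-1-methyl-11-oxo-11H-dibenzo[b,e][1,4]dioxepine-7-carboxylate | Cc1cc(OCOC)c(C=O)c2Oc3c(C=O)c(C(=O)OC(C)(C)C)c(OCOC)c(CO)c3OC(=O)c12 | intermediate
28 | tert-butyl 9-({[(2E)-4-tert-butoxy-4-oxobut-2-enoyl]oxy}methyl)-4,6-diformyl-3,8-bis(methoxymethoxy)-1-methyl-11-oxo-11H-dibenzo[b,e][1,4]dioxepine-7-carboxylate | Cc1cc(OCOC)c(C=O)c2Oc3c(C=O)c(C(=O)OC(C)(C)C)c(OCOC)c(COC(=O)/C=C/C(=O)OC(C)(C)C)c3OC(=O)c12 | intermediate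
29 | 9-({[(2E)-3-carboxyprop-2-enoyl]oxy}methyl)-4,6-diformyl-3,8-dihydroxy-1-methyl-11-oxo-11H-dibenzo[b,e][1,4]dioxepine-7-carboxylic acid (open formyl acid; not isolated) | Cc1cc(O)c(C=O)c2Oc3c(C=O)c(C(=O)O)c(O)c(COC(=O)/C=C/C(=O)O)c3OC(=O)c12 | intermediate
30 | (2E)-4-{[(1R)-11-formyl-1,4,10-trihydroxy-8-methyl-3,7-dioxo-1,3-dihydro-7H-2,6,12-trioxabenzo[5,6]cyclohepta[1,2-e]inden-5-yl]methoxy}-4-oxobut-2-enoic acid (CNP0379578.1; depsidone with (R)-hydroxyphthalide and hydrogen fumarate ester) | Cc1cc(O)c(C=O)c2c1C(=O)Oc1c(COC(=O)/C=C/C(=O)O)c(O)c3c(c1O2)[C@H](O)OC3=O | target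

**Totals**
Total step count: 19.
Longest linear sequence: 12 steps (steps 6–12, then 15–19).

**Steps most likely to fail**

Step 16 (ring closure). Under base the aroyl group can shift between the two adjacent catechol oxygens of 24, and the shifted phenoxide would close to the regioisomeric depsidone. The fallback forms the diaryl ether first and lactonises last; it sets out from 9 and 20 and comes back at 26. Acid 9 is alkylated (allyl bromide, K2CO3, DMF) to allyl 2-fluoro-3-formyl-4-(methoxymethoxy)-6-methylbenzoate F1. Catechol 20 is mono-allylated at the non-chelated 4-OH through its dianion (NaH 2.2 equiv, DMSO, allyl bromide 1.0 equiv) to give tert-butyl 4-(allyloxy)-3-{[(tert-butyldiphenylsilyl)oxy]methyl}-6-formyl-5-hydroxy-2-(methoxymethoxy)benzoate F2. Intermolecular SNAr of the single free phenoxide of F2 on F1 (K2CO3, DMF, 60 °C) gives allyl 2-[6-(allyloxy)-3-(tert-butoxycarbonyl)-5-{[(tert-butyldiphenylsilyl)oxy]methyl}-2-formyl-4-(methoxymethoxy)phenoxy]-3-formyl-4-(methoxymethoxy)-6-methylbenzoate F3. Pd(PPh3)4 with N-methylaniline removes both allyl groups to give 2-[3-(tert-butoxycarbonyl)-5-{[(tert-butyldiphenylsilyl)oxy]methyl}-2-formyl-6-hydroxy-4-(methoxymethoxy)phenoxy]-3-formyl-4-(methoxymethoxy)-6-methylbenzoic acid F4. This is lactonised under carbodiimide conditions at high dilution (DCC, cat. DMAP, CH2Cl2), avoiding the strong base that could trigger a Smiles rearrangement, to give 26.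

Step 11 (magnesiation and formylation). The arene is electron-rich and crowded, so deprotonation by the TMP base may be slow or incomplete. The fallback replaces C–H metalation by electrophilic bromination and halogen–magnesium exchange; it sets out from 17 and comes back at 19. NBS in DMF brominates the only free ring position to give tert-butyl 4-bromo-7-{[(tert-butyldiphenylsilyl)oxy]methyl}-6-(methoxymethoxy)-2,2-diphenyl-1,3-benzodioxole-5-carboxylate F5. Exchange with i-PrMgCl·LiCl (THF, −15 °C) followed by DMF then delivers 19.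

Step 10 (OMOM-directed lithiation). Lithiation next to the dioxole oxygen instead of next to OMOM would place the ester on the wrong carbon. The fallback fixes the position by electrophilic substitution; it sets out from 15 and comes back at 17. NBS in MeCN at 0 °C brominates ortho to OMOM and para to a dioxole oxygen to give {[6-bromo-5-(methoxymethoxy)-2,2-diphenyl-1,3-benzodioxol-4-yl]methoxy}(tert-butyl)diphenylsilane F6. Br–Li exchange (n-BuLi, THF, −78 °C) and trapping with Boc2O give 17.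

**Further compounds**
F1 | step 16 | allyl 2-fluoro-3-formyl-4-(methoxymethoxy)-6-methylbenzoate | Cc1cc(OCOC)c(C=O)c(F)c1C(=O)OCC=C
F2 | step 16 | tert-butyl 4-(allyloxy)-3-{[(tert-butyldiphenylsilyl)oxy]methyl}-6-formyl-5-hydroxy-2-(methoxymethoxy)benzoate | COCOc1c(C(=O)OC(C)(C)C)c(C=O)c(O)c(OCC=C)c1CO[Si](c2ccccc2)(c2ccccc2)C(C)(C)C
F3 | step 16 | allyl 2-[6-(allyloxy)-3-(tert-butoxycarbonyl)-5-{[(tert-butyldiphenylsilyl)oxy]methyl}-2-formyl-4-(methoxymethoxy)phenoxy]-3-formyl-4-(methoxymethoxy)-6-methylbenzoate | Cc1cc(OCOC)c(C=O)c(Oc2c(C=O)c(C(=O)OC(C)(C)C)c(OCOC)c(CO[Si](c3ccccc3)(c3ccccc3)C(C)(C)C)c2OCC=C)c1C(=O)OCC=C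
F4 | step 16 | 2-[3-(tert-butoxycarbonyl)-5-{[(tert-butyldiphenylsilyl)oxy]methyl}-2-formyl-6-hydroxy-4-(methoxymethoxy)phenoxy]-3-formyl-4-(methoxymethoxy)-6-methylbenzoic acid | Cc1cc(OCOC)c(C=O)c(Oc2c(C=O)c(C(=O)OC(C)(C)C)c(OCOC)c(CO[Si](c3ccccc3)(c3ccccc3)C(C)(C)C)c2O)c1C(=O)O
F5 | step 11 | tert-butyl 4-bromo-7-{[(tert-butyldiphenylsilyl)oxy]methyl}-6-(methoxymethoxy)-2,2-diphenyl-1,3-benzodioxole-5-carboxylate | COCOc1c(C(=O)OC(C)(C)C)c(Br)c2OC(c3ccccc3)(c3ccccc3)Oc2c1CO[Si](c4ccccc4)(c4ccccc4)C(C)(C)C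
F6 | step 10 | {[6-bromo-5-(methoxymethoxy)-2,2-diphenyl-1,3-benzodioxol-4-yl]methoxy}(tert-butyl)diphenylsilane | COCOc1c(Br)cc2OC(c3ccccc3)(c3ccccc3)Oc2c1CO[Si](c4ccccc4)(c4ccccc4)C(C)(C)C
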